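Numbering used: naphthoquinone C1–C8a (C1=O next to C2–OH, C4=O peri to C5–OH, C6 aroyl, C7 CH2–pyranone); ring A = methylresorcinol ring, ring B = benzo ring, ring C = quinone ring, ring D = pyranone.
Cuts, in retro order: five O–CH3 bonds; C1–C8a (ring C, from a 4-aryl-cyclobutenone as a masked aryl vinylketene); C7–CH2 (Negishi); C4–C4a (aryllithium + dimethyl squarate); C6–C(=O) (aryllithium + aldehyde); formyl C–C6.
Forward: ring B (1-bromo-4-chloro-2-methoxybenzene) is formylated between OMe and Cl, joined to ring A and oxidized to the benzophenone; Br/Li exchange at C4a and addition to dimethyl squarate give a temporary four-membered ring, whose carbonyl is transposed; ring D is coupled on at C7; heating then turns the cyclobutenone into ring C; oxidation and demethylation follow.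
Enabling feature: ring C is 1,4-dioxygenated with O at C2 and H at C3 and is fused to ring B at C4a/C8a, which is the hydroquinone delivered by 6π closure of the ketene O=C1=C2(OMe)–C3H=C4(OSi)–C4a onto C8a; C8a is the only free ortho CH of ring B (C5 carries OMe).
Stereochemistry: the target has no stereocentre; the carbinol and cyclobutenone stereocentres of intermediates are racemic and are destroyed on the way.
Key step: step 8

Assumption: intermediates with stereocentres (6, 10, 11, 13, 17 racemic; 12 a diastereomer mixture; likewise the fallback compounds) are written without configuration because every such centre is erased before the target.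

Step 1
Reactants: 1 1-bromo-4-chloro-2-methoxybenzene
Product: 3 3-bromo-6-chloro-2-methoxybenzaldehyde, via aryllithium 2 (not isolated)
Conditions: LiN(i-Pr)2, THF, −78 °C, 1 h; DMF, −78 → 0 °C; aq NH4Cl
Reagents that add atoms: N,N-dimethylformamide, CN(C)C=O
Why: Directed ortho-lithiation at the C–H flanked by OMe and Cl (the most acidic site, as in 3-chloroanisole) with an amide base that leaves C–Br untouched, followed by formylation of the aryllithium with DMF, should give the aldehyde.

Step 2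
Reactants: 3 3-bromo-6-chloro-2-methoxybenzaldehyde; 4 2-bromo-1,5-dimethoxy-3-methylbenzene
Product: 6 (3-bromo-6-chloro-2-methoxyphenyl)(2,4-dimethoxy-6-methylphenyl)methanol, via aryllithium 5 (not isolated)
Conditions: 4, n-BuLi, THF, −78 °C, 20 min; add 3, −78 °C; aq NH4Cl
Reagents that add atoms: none
Why: Bromine–lithium exchange on 4 and 1,2-addition of the aryllithium to the aldehyde at −78 °C should outrun any exchange with the halides of 3; the new carbinol centre is racemic and is removed in step 3.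

Step 3
Reactants: 6 (3-bromo-6-chloro-2-methoxyphenyl)(2,4-dimethoxy-6-methylphenyl)methanol
Product: 7 (3-bromo-6-chloro-2-methoxyphenyl)(2,4-dimethoxy-6-methylphenyl)methanone
Conditions: Dess–Martin periodinane, CH2Cl2, 0 °C → rt
Reagents that add atoms: none
Why: Dess–Martin oxidation of a hindered benzhydrol should give the tetra-ortho-substituted benzophenone without touching the aryl halides.

Step 4
Reactants: 7 (3-bromo-6-chloro-2-methoxyphenyl)(2,4-dimethoxy-6-methylphenyl)methanone; 8 3,4-dimethoxycyclobut-3-ene-1,2-dione (dimethyl squarate)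
Product: 11 4-[(tert-butyldimethylsilyl)oxy]-4-[4-chloro-3-(2,4-dimethoxy-6-methylbenzoyl)-2-methoxyphenyl]-2,3-dimethoxycyclobut-2-en-1-one, via aryllithium 9 (not isolated), via lithium alkoxide 10 (not isolated)
Conditions: n-BuLi (1.05 equiv), THF, −90 → −78 °C, 10 min; cannulate into 8 (1.3 equiv), THF, −78 °C; TBSOTf, −78 → 0 °C
Reagents that add atoms: tert-butyldimethylsilyl trifluoromethanesulfonate, CC(C)(C)[Si](C)(C)OS(=O)(=O)C(F)(F)F
Why: Br/Li exchange at C4a should be faster than attack on the twisted tetra-ortho-substituted ketone and leaves C–Cl intact, and 1,2-addition of the aryllithium to dimethyl squarate with in-situ O-silylation is the standard entry to 4-aryl-4-oxycyclobutenones; the new quaternary centre is racemic.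

Step 5
Reactants: 11 4-[(tert-butyldimethylsilyl)oxy]-4-[4-chloro-3-(2,4-dimethoxy-6-methylbenzoyl)-2-methoxyphenyl]-2,3-dimethoxycyclobut-2-en-1-one
Product: 13 4-[(tert-butyldimethylsilyl)oxy]-4-[4-chloro-3-(2,4-dimethoxy-6-methylbenzoyl)-2-methoxyphenyl]-2-methoxycyclobut-2-en-1-one, via cyclobutenol 12 (not isolated)
Conditions: NaBH4, CeCl3·7H2O, MeOH–THF, −78 → −40 °C; then 1 M HCl, THF, 0 °C
Reagents that add atoms: water, O
Why: Luche 1,2-reduction of the vinylogous-ester carbonyl and acid-induced allylic ionization with hydrolysis of the resulting oxocarbenium ion (a Stork–Danheiser carbonyl transposition, as in the reductive preparation of semisquaric esters from squarates) should place the carbonyl next to the remaining OMe and leave H on the other alkene carbon, while the hindered benzophenone is not reduced at low temperature; the carbinol centre of 12 is erased.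

Step 6
Reactants: 14 4-methoxy-6-methyl-2H-pyran-2-one
Product: 15 6-(bromomethyl)-4-methoxy-2H-pyran-2-one
Conditions: N-bromosuccinimide, AIBN (cat.), PhCF3, 85 °C
Reagents that add atoms: N-bromosuccinimide, O=C1CCC(=O)N1Br
Why: Wohl–Ziegler radical bromination should occur at the 6-methyl group, the allylic-type position of the pyranone.

Step 7
Reactants: 13 4-[(tert-butyldimethylsilyl)oxy]-4-[4-chloro-3-(2,4-dimethoxy-6-methylbenzoyl)-2-methoxyphenyl]-2-methoxycyclobut-2-en-1-one; 15 6-(bromomethyl)-4-methoxy-2H-pyran-2-one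
Product: 17 4-[(tert-butyldimethylsilyl)oxy]-4-{3-(2,4-dimethoxy-6-methylbenzoyl)-2-methoxy-4-[(4-methoxy-2-oxo-2H-pyran-6-yl)methyl]phenyl}-2-methoxycyclobut-2-en-1-one, via organozinc bromide 16 (not isolated)
Conditions: 15, Zn dust, LiCl, THF, 25 °C; then 13, Pd(OAc)2 (3 mol %), SPhos (6 mol %), THF, 40 °C
Reagents that add atoms: none
Why: Zinc insertion into the allylic-type bromide and Negishi coupling (zerovalent palladium with a biaryl phosphine) with the aryl chloride activated by the ortho aroyl group should proceed base-free and below the temperature at which the cyclobutenone opens; the acidic ArCH2 group is thus created only after the last organolithium step.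

Step 8
Reactants: 17 4-[(tert-butyldimethylsilyl)oxy]-4-{3-(2,4-dimethoxy-6-methylbenzoyl)-2-methoxy-4-[(4-methoxy-2-oxo-2H-pyran-6-yl)methyl]phenyl}-2-methoxycyclobut-2-en-1-one
Product: 19 4-[(tert-butyldimethylsilyl)oxy]-6-(2,4-dimethoxy-6-methylbenzoyl)-2,5-dimethoxy-7-[(4-methoxy-2-oxo-2H-pyran-6-yl)methyl]naphthalen-1-ol, via dienylketene 18 (not isolated)
Conditions: p-xylene (0.01 M, degassed), 138 °C, 2 h
Reagents that add atoms: none
Why: Heating should open the temporary four-membered ring by conrotatory 4π-electrocyclic cleavage of the cyclobutenone C1–C4 bond with the silyloxy group rotating outward, so that dienylketene 18 carries ring B cis to the ketene; the ketene carbon (future C1) then bonds to C8a in a thermal disrotatory 6π-electrocyclization and the resulting cyclohexadienone tautomerizes to naphthol 19. The closest known reaction type is the Moore rearrangement of 4-aryl-4-oxycyclobutenones, the cyclobutenone form of the Danheiser benzannulation. The only ring closed is the six-membered ring C, by a 6π-electrocyclic closure onto the arene (formally 6-endo at the ketene carbon). No stereocentre is created and the racemic cyclobutenone centre is erased. The step needs outward rotation of the oxygen substituent (secured by the donor OSi group), closure at C8a only (C5, the other ortho position, carries OMe) and OMe at C2 with H at C3 (secured in step 5, because the substituent on the cyclobutenone carbon next to its carbonyl ends up next to the new bond). Being pericyclic, the closure does not depend on the nucleophilicity of C8a, which lies para to the deactivating aroyl group, and no free OH is present that could intercept the ketene.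

Step 9
Reactants: 19 4-[(tert-butyldimethylsilyl)oxy]-6-(2,4-dimethoxy-6-methylbenzoyl)-2,5-dimethoxy-7-[(4-methoxy-2-oxo-2H-pyran-6-yl)methyl]naphthalen-1-ol
Product: 20 6-(2,4-dimethoxy-6-methylbenzoyl)-2,5-dimethoxy-7-[(4-methoxy-2-oxo-2H-pyran-6-yl)methyl]naphthalene-1,4-dione
Conditions: PhI(OAc)2, MeCN–H2O, 0 °C
Reagents that add atoms: none
Why: Oxidative desilylation of a hydroquinone mono-silyl ether with a hypervalent iodine reagent (ligand exchange at the naphthol oxygen, then loss of the silyl group from the para oxygen) should give the 1,4-quinone.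

Step 10
Reactants: 20 6-(2,4-dimethoxy-6-methylbenzoyl)-2,5-dimethoxy-7-[(4-methoxy-2-oxo-2H-pyran-6-yl)methyl]naphthalene-1,4-dione
Product: 21 6-(2,4-dihydroxy-6-methylbenzoyl)-2,5-dihydroxy-7-[(4-hydroxy-2-oxo-2H-pyran-6-yl)methyl]naphthalene-1,4-dione (CNP0158797.0)
Conditions: BBr3 (15 equiv), CH2Cl2, −78 °C → rt; H2O
Reagents that add atoms: none
Why: Lewis-acid ether cleavage with BBr3 should remove all five methyl groups, since the C2 and pyranone methoxy groups are vinylogous methyl esters, the C5 methoxy group is peri to C4=O and the two ring A ethers are ordinary aryl methyl ethers, while quinone, pyranone and benzophenone survive.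

Compound list
1 | 1-bromo-4-chloro-2-methoxybenzene | COc1cc(Cl)ccc1Br | starting material
2 | (3-bromo-6-chloro-2-methoxyphenyl)lithium | COc1c(Br)ccc(Cl)c1[Li] | intermediate
3 | 3-bromo-6-chloro-2-methoxybenzaldehyde | COc1c(Br)ccc(Cl)c1C=O | intermediate
4 | 2-bromo-1,5-dimethoxy-3-methylbenzene | Cc1cc(OC)cc(OC)c1Br | starting material
5 | (2,4-dimethoxy-6-methylphenyl)lithium | Cc1cc(OC)cc(OC)c1[Li] | intermediate
6 | (3-bromo-6-chloro-2-methoxyphenyl)(2,4-dimethoxy-6-methylphenyl)methanol (racemic) | Cc1cc(OC)cc(OC)c1C(O)c1c(Cl)ccc(Br)c1OC | intermediate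
7 | (3-bromo-6-chloro-2-methoxyphenyl)(2,4-dimethoxy-6-methylphenyl)methanone | Cc1cc(OC)cc(OC)c1C(=O)c1c(Cl)ccc(Br)c1OC | intermediate
8 | 3,4-dimethoxycyclobut-3-ene-1,2-dione (dimethyl squarate) | COC1=C(OC)C(=O)C1=O | starting material
9 | [4-chloro-3-(2,4-dimethoxy-6-methylbenzoyl)-2-methoxyphenyl]lithium | Cc1cc(OC)cc(OC)c1C(=O)c1c(Cl)ccc([Li])c1OC | intermediate
10 | lithium 1-[4-chloro-3-(2,4-dimethoxy-6-methylbenzoyl)-2-methoxyphenyl]-2,3-dimethoxy-4-oxocyclobut-2-en-1-olate (racemic) | COC1=C(OC)C(O[Li])(c2ccc(Cl)c(C(=O)c3c(C)cc(OC)cc3OC)c2OC)C1=O | intermediate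
11 | 4-[(tert-butyldimethylsilyl)oxy]-4-[4-chloro-3-(2,4-dimethoxy-6-methylbenzoyl)-2-methoxyphenyl]-2,3-dimethoxycyclobut-2-en-1-one (racemic) | COC1=C(OC)C(O[Si](C)(C)C(C)(C)C)(c2ccc(Cl)c(C(=O)c3c(C)cc(OC)cc3OC)c2OC)C1=O | intermediate
12 | 4-[(tert-butyldimethylsilyl)oxy]-4-[4-chloro-3-(2,4-dimethoxy-6-methylbenzoyl)-2-methoxyphenyl]-2,3-dimethoxycyclobut-2-en-1-ol (diastereomer mixture) | COC1=C(OC)C(O[Si](C)(C)C(C)(C)C)(c2ccc(Cl)c(C(=O)c3c(C)cc(OC)cc3OC)c2OC)C1O | intermediate
13 | 4-[(tert-butyldimethylsilyl)oxy]-4-[4-chloro-3-(2,4-dimethoxy-6-methylbenzoyl)-2-methoxyphenyl]-2-methoxycyclobut-2-en-1-one (racemic) | COC1=CC(O[Si](C)(C)C(C)(C)C)(c2ccc(Cl)c(C(=O)c3c(C)cc(OC)cc3OC)c2OC)C1=O | intermediate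
14 | 4-methoxy-6-methyl-2H-pyran-2-one | Cc1cc(OC)cc(=O)o1 | starting material
15 | 6-(bromomethyl)-4-methoxy-2H-pyran-2-one | BrCc1cc(OC)cc(=O)o1 | intermediate
16 | [(4-methoxy-2-oxo-2H-pyran-6-yl)methyl]zinc bromide | Br[Zn]Cc1cc(OC)cc(=O)o1 | intermediate
17 | 4-[(tert-butyldimethylsilyl)oxy]-4-{3-(2,4-dimethoxy-6-methylbenzoyl)-2-methoxy-4-[(4-methoxy-2-oxo-2H-pyran-6-yl)methyl]phenyl}-2-methoxycyclobut-2-en-1-one (racemic) | COC1=CC(O[Si](C)(C)C(C)(C)C)(c2ccc(Cc3cc(OC)cc(=O)o3)c(C(=O)c3c(C)cc(OC)cc3OC)c2OC)C1=O | intermediate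
18 | (E)-4-[(tert-butyldimethylsilyl)oxy]-4-{3-(2,4-dimethoxy-6-methylbenzoyl)-2-methoxy-4-[(4-methoxy-2-oxo-2H-pyran-6-yl)methyl]phenyl}-2-methoxybuta-1,3-dien-1-one (dienylketene) | O=C=C(OC)/C=C(/O[Si](C)(C)C(C)(C)C)c1ccc(Cc2cc(OC)cc(=O)o2)c(C(=O)c2c(C)cc(OC)cc2OC)c1OC | intermediate
19 | 4-[(tert-butyldimethylsilyl)oxy]-6-(2,4-dimethoxy-6-methylbenzoyl)-2,5-dimethoxy-7-[(4-methoxy-2-oxo-2H-pyran-6-yl)methyl]naphthalen-1-ol | COc1cc(O[Si](C)(C)C(C)(C)C)c2c(OC)c(C(=O)c3c(C)cc(OC)cc3OC)c(Cc3cc(OC)cc(=O)o3)cc2c1O | intermediate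
20 | 6-(2,4-dimethoxy-6-methylbenzoyl)-2,5-dimethoxy-7-[(4-methoxy-2-oxo-2H-pyran-6-yl)methyl]naphthalene-1,4-dione | COC1=CC(=O)c2c(OC)c(C(=O)c3c(C)cc(OC)cc3OC)c(Cc3cc(OC)cc(=O)o3)cc2C1=O | intermediate
21 | 6-(2,4-dihydroxy-6-methylbenzoyl)-2,5-dihydroxy-7-[(4-hydroxy-2-oxo-2H-pyran-6-yl)methyl]naphthalene-1,4-dione (CNP0158797.0) | Cc1cc(O)cc(O)c1C(=O)c1c(Cc2cc(O)cc(=O)o2)cc2c(c1O)C(=O)C=C(O)C2=O | target

Total step count: 10. Longest linear sequence: 9 steps (steps 1–5 and 7–10); step 6 is a one-step side branch.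

Steps most likely to fail

Step 7. What may go wrong: coupling of the zinc reagent through ring carbon C3 of the pyranone instead of its CH2 group, self-condensation of the zinc reagent, or oxidative addition at the hindered chloride so slow that the cyclobutenone begins to open. Fallback (ring D is built instead of coupled on), setting out from 13 and coming back at 21: Negishi coupling of 13 with allylzinc bromide (Pd(OAc)2, SPhos, THF, 25 °C) should give the allyl compound F1. Cleavage with OsO4 (cat.), NaIO4 and 2,6-lutidine in dioxane–H2O should give the arylacetaldehyde F2. Addition of the lithium dienolate of 2,2,6-trimethyl-4H-1,3-dioxin-4-one (LiN(SiMe3)2, THF, −78 °C) should give the aldol F3, and Dess–Martin oxidation the β-keto-dioxinone F4. Heating F4 in p-xylene at 138 °C should open both temporary rings in one pot: retro-[4+2] loss of acetone gives an acylketene that closes to the 4-hydroxy-2-pyranone, and the Moore rearrangement of step 8 gives the naphthol F5. Oxidation with (NH4)2Ce(NO3)6 in MeCN–H2O should give the quinone F6, and BBr3 as in step 10 returns to the route at 21.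

Step 4. What may go wrong: addition of n-BuLi or of aryllithium 9 to the ketone, electron transfer to the benzophenone, or lithiation next to chlorine followed by loss of LiCl. Fallback (the C6 carbonyl is carried through the organolithium step as a protected carbinol), setting out from 6 and coming back at 11: TESOTf and 2,6-lutidine should convert 6 into the triethylsilyl ether F7. n-BuLi, then 8, then TBSOTf (as in step 4) should give the cyclobutenone F8. HF·pyridine in THF–pyridine at 0 °C should remove only the secondary triethylsilyl group to give the carbinol F9, and Dess–Martin oxidation returns to the route at 11.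

Step 5. What may go wrong: ionization at the silyloxy-bearing carbon instead of the secondary carbinol (leading to an aryl-cyclobutenedione), loss of the silyl ether, or partial reduction of the benzophenone. Fallback (the two squarate carbonyls are differentiated before the aryl group is added, so the aryl adduct needs no reduction), setting out from 7 and coming back at 13: 8 is reduced with LiAlH(Ot-Bu)3 (THF, −78 °C) to the hydroxycyclobutenone F10, which with MeOH and BF3·OEt2 (cat.) should give the monoketal F11. Aryllithium 9, made from 7 as in step 4, is added to F11 at −78 °C and the alkoxide is silylated with TBSOTf to give the ketal F12. Oxalic acid on wet silica gel in CH2Cl2 should hydrolyse the ketal and return to the route at 13.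

Further compounds
F1 | step 7 | 4-[(tert-butyldimethylsilyl)oxy]-4-[4-allyl-3-(2,4-dimethoxy-6-methylbenzoyl)-2-methoxyphenyl]-2-methoxycyclobut-2-en-1-one | COC1=CC(O[Si](C)(C)C(C)(C)C)(c2ccc(CC=C)c(C(=O)c3c(C)cc(OC)cc3OC)c2OC)C1=O
F2 | step 7 | 2-{4-[1-[(tert-butyldimethylsilyl)oxy]-3-methoxy-4-oxocyclobut-2-en-1-yl]-2-(2,4-dimethoxy-6-methylbenzoyl)-3-methoxyphenyl}acetaldehyde | COC1=CC(O[Si](C)(C)C(C)(C)C)(c2ccc(CC=O)c(C(=O)c3c(C)cc(OC)cc3OC)c2OC)C1=O
F3 | step 7 | 6-(3-{4-[1-[(tert-butyldimethylsilyl)oxy]-3-methoxy-4-oxocyclobut-2-en-1-yl]-2-(2,4-dimethoxy-6-methylbenzoyl)-3-methoxyphenyl}-2-hydroxypropyl)-2,2-dimethyl-4H-1,3-dioxin-4-one | COC1=CC(O[Si](C)(C)C(C)(C)C)(c2ccc(CC(O)CC3=CC(=O)OC(C)(C)O3)c(C(=O)c3c(C)cc(OC)cc3OC)c2OC)C1=O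
F4 | step 7 | 6-(3-{4-[1-[(tert-butyldimethylsilyl)oxy]-3-methoxy-4-oxocyclobut-2-en-1-yl]-2-(2,4-dimethoxy-6-methylbenzoyl)-3-methoxyphenyl}-2-oxopropyl)-2,2-dimethyl-4H-1,3-dioxin-4-one | COC1=CC(O[Si](C)(C)C(C)(C)C)(c2ccc(CC(=O)CC3=CC(=O)OC(C)(C)O3)c(C(=O)c3c(C)cc(OC)cc3OC)c2OC)C1=O
F5 | step 7 | 4-[(tert-butyldimethylsilyl)oxy]-6-(2,4-dimethoxy-6-methylbenzoyl)-7-[(4-hydroxy-2-oxo-2H-pyran-6-yl)methyl]-2,5-dimethoxynaphthalen-1-ol | COc1cc(O[Si](C)(C)C(C)(C)C)c2c(OC)c(C(=O)c3c(C)cc(OC)cc3OC)c(Cc3cc(O)cc(=O)o3)cc2c1O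
F6 | step 7 | 6-(2,4-dimethoxy-6-methylbenzoyl)-7-[(4-hydroxy-2-oxo-2H-pyran-6-yl)methyl]-2,5-dimethoxynaphthalene-1,4-dione | COC1=CC(=O)c2c(OC)c(C(=O)c3c(C)cc(OC)cc3OC)c(Cc3cc(O)cc(=O)o3)cc2C1=O
F7 | step 4 | [(3-bromo-6-chloro-2-methoxyphenyl)(2,4-dimethoxy-6-methylphenyl)methoxy]triethylsilane | Cc1cc(OC)cc(OC)c1C(O[Si](CC)(CC)CC)c1c(Cl)ccc(Br)c1OC
F8 | step 4 | 4-[(tert-butyldimethylsilyl)oxy]-4-(4-chloro-3-{(2,4-dimethoxy-6-methylphenyl)[(triethylsilyl)oxy]methyl}-2-methoxyphenyl)-2,3-dimethoxycyclobut-2-en-1-one | COC1=C(OC)C(O[Si](C)(C)C(C)(C)C)(c2ccc(Cl)c(C(O[Si](CC)(CC)CC)c3c(C)cc(OC)cc3OC)c2OC)C1=O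
F9 | step 4 | 4-[(tert-butyldimethylsilyl)oxy]-4-{4-chloro-3-[(2,4-dimethoxy-6-methylphenyl)(hydroxy)methyl]-2-methoxyphenyl}-2,3-dimethoxycyclobut-2-en-1-one | COC1=C(OC)C(O[Si](C)(C)C(C)(C)C)(c2ccc(Cl)c(C(O)c3c(C)cc(OC)cc3OC)c2OC)C1=O
F10 | step 5 | 4-hydroxy-2,3-dimethoxycyclobut-2-en-1-one | COC1=C(OC)C(O)C1=O
F11 | step 5 | 3,4,4-trimethoxycyclobut-2-en-1-one | COC1=CC(=O)C1(OC)OC
F12 | step 5 | tert-butyl({1-[4-chloro-3-(2,4-dimethoxy-6-methylbenzoyl)-2-methoxyphenyl]-3,4,4-trimethoxycyclobut-2-en-1-yl}oxy)dimethylsilane | COC1=CC(O[Si](C)(C)C(C)(C)C)(c2ccc(Cl)c(C(=O)c3c(C)cc(OC)cc3OC)c2OC)C1(OC)OC
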